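## Retrosynthetic overview

1. Numbering (elemane): vinyl C1=C2 and methyl C14 on quaternary C10; C5 carries the formyl-oxirane (C4, C3, C15); C6 carries the ester; C7–C11(=C13)–C12(=O)–O–C8 is the methylene lactone (ring B); C9 carries OH; C5–C10 is the cyclohexane (ring A).
2. Endgame: the formyl-oxirane comes from an isopropenyl group (allylic oxidation at C15, Sharpless epoxidation at C4, oxidation to the aldehyde), after C6 acylation of the cyclised alcohol.
3. Key disconnection C6–C7: ring A is closed last by an intramolecular Nozaki–Hiyama allylation of a C6 aldehyde by a 3-(bromomethyl)butenolide (ring B already present). This one operation gives ring A, the exo-methylene lactone, the free C6–OH and both the C6 and C7 stereocentres. The enabling feature is that the C6 carbinol is bonded to C7, the β-carbon of the methylene lactone cis-fused to ring A at C7–C8, so that O–C6–C7–C11=C13 is a homoallylic alcohol (carbonyl-allylation retron) and C8 on the butenolide steers the tethered attack.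
4. Ring B comes from a C8 aldehyde: Felkin alkynylation (C7–C8), hydroxyl-directed hydroalumination/iodination, palladium-catalysed carbonylative lactonisation.
5. The C5/C10 tertiary/quaternary pair comes from an Ireland–Claisen rearrangement of a (Z)-allylic senecioate (the C5–C10 bond is the one the biosynthetic Cope rearrangement makes), controlled by C9 from (S)-glyceraldehyde acetonide. Ring order: dioxolane (temporary) → ring B → ring A → oxirane.

Key step: step 18

Remark: (S)-glyceraldehyde acetonide is taken as a commercial starting material, and the facial sense of step 6 is assumed to follow the model known for (Z)-alkenyl dioxolanes (allylic H eclipsing the alkene, new bond anti to the allylic C–O bond).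

## Route

Step 1
Reactants: 1 (S)-2,2-dimethyl-1,3-dioxolane-4-carbaldehyde
Product: 2 (R)-4-ethynyl-2,2-dimethyl-1,3-dioxolane
Conditions: dimethyl (1-diazo-2-oxopropyl)phosphonate, K2CO3, MeOH, 0 °C → rt
Reagents that add atoms: dimethyl (1-diazo-2-oxopropyl)phosphonate, CC(=O)C(=[N+]=[N-])P(=O)(OC)OC
Why: Ohira–Bestmann (Seyferth–Gilbert) homologation converts the aldehyde into the terminal alkyne under mild carbonate conditions that should leave the α-stereocentre intact (the descriptor changes from S to R only through the CIP priorities).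

Step 2
Reactants: 2 (R)-4-ethynyl-2,2-dimethyl-1,3-dioxolane
Product: 4 methyl 3-[(4R)-2,2-dimethyl-1,3-dioxolan-4-yl]prop-2-ynoate, via lithium acetylide 3 (not isolated)
Conditions: n-BuLi, THF, −78 °C; then ClCO2Me, −78 → 0 °C
Reagents that add atoms: methyl chloroformate, COC(Cl)=O
Why: C-acylation of a lithium acetylide with a chloroformate is a standard alkynoate synthesis and does not touch the dioxolane stereocentre.

Step 3
Reactants: 4 methyl 3-[(4R)-2,2-dimethyl-1,3-dioxolan-4-yl]prop-2-ynoate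
Product: 5 methyl (2Z)-3-[(4R)-2,2-dimethyl-1,3-dioxolan-4-yl]but-2-enoate
Conditions: Me2CuLi (from MeLi and CuI), THF, −78 °C; MeOH then aq. NH4Cl at −78 °C
Reagents that add atoms: lithium dimethylcuprate, [Li+].C[Cu-]C
Why: syn-carbocupration of the alkynoate and cold protonation of the alkenylcuprate with retention place the new methyl and H cis, which should give the (Z)-enoate with the dioxolane carbon (C9) cis to the ester carbon.

Step 4
Reactants: 5 methyl (2Z)-3-[(4R)-2,2-dimethyl-1,3-dioxolan-4-yl]but-2-enoate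
Product: 6 (2Z)-3-[(4R)-2,2-dimethyl-1,3-dioxolan-4-yl]but-2-en-1-ol
Conditions: i-Bu2AlH (2.2 equiv), CH2Cl2, −78 °C; aq. KNaC4H4O6
Reagents that add atoms: none
Why: 1,2-reduction of the enoate by i-Bu2AlH gives the allylic alcohol without changing the alkene geometry.

Step 5
Reactants: 6 (2Z)-3-[(4R)-2,2-dimethyl-1,3-dioxolan-4-yl]but-2-en-1-ol; 7 3-methylbut-2-enoic acid
Product: 8 (2Z)-3-[(4R)-2,2-dimethyl-1,3-dioxolan-4-yl]but-2-en-1-yl 3-methylbut-2-enoate
Conditions: N,N'-dicyclohexylcarbodiimide, DMAP (cat.), CH2Cl2, 0 °C → rt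
Reagents that add atoms: none
Why: Steglich esterification of an unhindered primary allylic alcohol is reliable and creates no stereocentre.

Step 6
Reactants: 8 (2Z)-3-[(4R)-2,2-dimethyl-1,3-dioxolan-4-yl]but-2-en-1-yl 3-methylbut-2-enoate
Product: 12 (2S,3S)-3-[(4R)-2,2-dimethyl-1,3-dioxolan-4-yl]-3-methyl-2-(prop-1-en-2-yl)pent-4-enoic acid, via lithium dienolate 9 (not isolated), via silyl ketene acetal 10 (not isolated), via trimethylsilyl ester 11 (not isolated)
Conditions: LiN(i-Pr)2, THF–DMPU, −78 °C; Me3SiCl–Et3N, −78 → 50 °C; then aq. citric acid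
Reagents that add atoms: none
Why: Ireland–Claisen rearrangement, in which γ-deprotonation of the s-cis senecioate should give the dienolate with O–Li cis to the isopropenyl group, and its silyl ketene acetal should rearrange through a chair with the isopropenyl group equatorial and C9 of the (Z)-alkene axial (this fixes C5 relative to C10), while the C9 stereocentre (C9–H eclipsing the alkene to avoid A(1,3) strain, C5–C10 bond formed anti to the C9–O bond) should fix the absolute sense.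

Step 7
Reactants: 12 (2S,3S)-3-[(4R)-2,2-dimethyl-1,3-dioxolan-4-yl]-3-methyl-2-(prop-1-en-2-yl)pent-4-enoic acid
Product: 13 (2S,3S)-3-[(4R)-2,2-dimethyl-1,3-dioxolan-4-yl]-3-methyl-2-(prop-1-en-2-yl)pent-4-en-1-ol
Conditions: LiAlH4, Et2O, 0 °C → rt
Reagents that add atoms: none
Why: hydride reduction of the carboxylic acid gives the primary alcohol (C6), and the isolated alkenes and the acetonide are inert to LiAlH4.

Step 8
Reactants: 13 (2S,3S)-3-[(4R)-2,2-dimethyl-1,3-dioxolan-4-yl]-3-methyl-2-(prop-1-en-2-yl)pent-4-en-1-ol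
Product: 14 4-methoxybenzyl ether of 13
Conditions: NaH, 4-methoxybenzyl chloride, Bu4NI (cat.), DMF, 0 °C → rt
Reagents that add atoms: 4-methoxybenzyl chloride, COc1ccc(CCl)cc1
Why: Williamson etherification protects C6–OH as an ether that survives acid, base, hydride and organometallic steps and is removed oxidatively later.

Step 9
Reactants: 14 4-methoxybenzyl ether of 13
Product: 15 (2R,3S,4S)-3-ethenyl-5-[(4-methoxyphenyl)methoxy]-3-methyl-4-(prop-1-en-2-yl)pentane-1,2-diol
Conditions: AcOH–H2O (4:1), 45 °C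
Reagents that add atoms: none
Why: mild acid hydrolysis of the terminal acetonide frees the C8/C9 diol while the benzyl-type ether and the alkenes should survive.

Step 10
Reactants: 15 (2R,3S,4S)-3-ethenyl-5-[(4-methoxyphenyl)methoxy]-3-methyl-4-(prop-1-en-2-yl)pentane-1,2-diol
Product: 16 1,2-bis(triethylsilyl) ether of 15
Conditions: Et3SiOTf, 2,6-lutidine, CH2Cl2, −78 → 0 °C
Reagents that add atoms: triethylsilyl trifluoromethanesulfonate, CC[Si](CC)(CC)OS(=O)(=O)C(F)(F)F
Why: the silyl triflate silylates both the primary and the hindered neopentyl secondary hydroxyl.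

Step 11
Reactants: 16 1,2-bis(triethylsilyl) ether of 15
Product: 17 (2R,3S,4S)-3-ethenyl-5-[(4-methoxyphenyl)methoxy]-3-methyl-4-(prop-1-en-2-yl)-2-[(triethylsilyl)oxy]pentanal
Conditions: (COCl)2, DMSO, CH2Cl2, −78 → −30 °C; then Et3N, −78 → 0 °C
Reagents that add atoms: none
Why: under Swern conditions a primary triethylsilyl ether is cleaved and oxidised to the aldehyde (selective oxidative desilylation) while the hindered secondary silyl ether at C9 stays.

Step 12
Reactants: 17 (2R,3S,4S)-3-ethenyl-5-[(4-methoxyphenyl)methoxy]-3-methyl-4-(prop-1-en-2-yl)-2-[(triethylsilyl)oxy]pentanal; 18 1-methoxy-4-[(prop-2-yn-1-yloxy)methyl]benzene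
Product: 19 (4S,5R,6S,7S)-6-ethenyl-1,8-bis[(4-methoxyphenyl)methoxy]-6-methyl-7-(prop-1-en-2-yl)-5-[(triethylsilyl)oxy]oct-2-yn-4-ol
Conditions: 18, n-BuLi, THF, −78 °C; then 17, −78 °C; aq. NH4Cl
Reagents that add atoms: none
Why: acetylide addition to the α-silyloxy aldehyde under non-chelating conditions should follow the Felkin–Anh/Cornforth model (C9–O opposed to C=O, the bulky quaternary C10 anti to the nucleophile) and give the 8,9-anti adduct, which is the cis C8/C9 oxygen pattern of ring A.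

Step 13
Reactants: 19 (4S,5R,6S,7S)-6-ethenyl-1,8-bis[(4-methoxyphenyl)methoxy]-6-methyl-7-(prop-1-en-2-yl)-5-[(triethylsilyl)oxy]oct-2-yn-4-ol
Product: 21 (2Z,4S,5R,6S,7S)-6-ethenyl-2-iodo-1,8-bis[(4-methoxyphenyl)methoxy]-6-methyl-7-(prop-1-en-2-yl)-5-[(triethylsilyl)oxy]oct-2-en-4-ol, via alkenylalanate 20 (not isolated)
Conditions: NaAlH2(OCH2CH2OMe)2 (Red-Al), THF, 0 °C → rt; then I2, −78 °C
Reagents that add atoms: iodine, II
Why: hydroxyl-directed trans-hydroalumination of the propargylic alcohol puts aluminium on the distal alkyne carbon (C11) cis to C8, and iodinolysis with retention gives the (Z)-γ-hydroxy alkenyl iodide.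

Step 14
Reactants: 21 (2Z,4S,5R,6S,7S)-6-ethenyl-2-iodo-1,8-bis[(4-methoxyphenyl)methoxy]-6-methyl-7-(prop-1-en-2-yl)-5-[(triethylsilyl)oxy]oct-2-en-4-ol
Product: 22 (5S)-5-{(1R,2S,3S)-2-ethenyl-4-[(4-methoxyphenyl)methoxy]-2-methyl-3-(prop-1-en-2-yl)-1-[(triethylsilyl)oxy]butyl}-3-{[(4-methoxyphenyl)methoxy]methyl}furan-2(5H)-one
Conditions: PdCl2(PPh3)2 (5 mol%), K2CO3, CO (1 atm), THF, 40 °C
Reagents that add atoms: carbon monoxide, [C-]#[O+]
Why: oxidative addition of the alkenyl iodide to zerovalent palladium, CO insertion and capture of the acylpalladium by the cis γ-hydroxyl (carbonylative lactonisation) closes the butenolide ring B with C8 unchanged.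

Step 15
Reactants: 22 (5S)-5-{(1R,2S,3S)-2-ethenyl-4-[(4-methoxyphenyl)methoxy]-2-methyl-3-(prop-1-en-2-yl)-1-[(triethylsilyl)oxy]butyl}-3-{[(4-methoxyphenyl)methoxy]methyl}furan-2(5H)-one
Product: 23 (5S)-5-{(1R,2S,3S)-2-ethenyl-4-hydroxy-2-methyl-3-(prop-1-en-2-yl)-1-[(triethylsilyl)oxy]butyl}-3-(hydroxymethyl)furan-2(5H)-one
Conditions: DDQ (2.5 equiv), CH2Cl2–pH 7 buffer, 0 °C → rt
Reagents that add atoms: none
Why: oxidative cleavage of both 4-methoxybenzyl ethers by DDQ is neutral and should leave the silyl ether, the butenolide and the alkenes untouched.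

Step 16
Reactants: 23 (5S)-5-{(1R,2S,3S)-2-ethenyl-4-hydroxy-2-methyl-3-(prop-1-en-2-yl)-1-[(triethylsilyl)oxy]butyl}-3-(hydroxymethyl)furan-2(5H)-one
Product: 24 (5S)-3-(bromomethyl)-5-{(1R,2S,3S)-2-ethenyl-4-hydroxy-2-methyl-3-(prop-1-en-2-yl)-1-[(triethylsilyl)oxy]butyl}furan-2(5H)-one
Conditions: NBS, Me2S, CH2Cl2, −20 → 0 °C
Reagents that add atoms: N-bromosuccinimide, BrN1C(=O)CCC1=O
Why: Corey–Kim halogenation converts allylic alcohols into bromides selectively, because the hindered saturated primary alcohol (C6–OH) only forms a reversible alkoxysulfonium salt and is returned on work-up.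

Step 17
Reactants: 24 (5S)-3-(bromomethyl)-5-{(1R,2S,3S)-2-ethenyl-4-hydroxy-2-methyl-3-(prop-1-en-2-yl)-1-[(triethylsilyl)oxy]butyl}furan-2(5H)-one
Product: 25 (2S,3S,4R)-4-[(2S)-4-(bromomethyl)-5-oxo-2,5-dihydrofuran-2-yl]-3-ethenyl-3-methyl-2-(prop-1-en-2-yl)-4-[(triethylsilyl)oxy]butanal
Conditions: Dess–Martin periodinane, NaHCO3, CH2Cl2, 0 °C; used crude at once
Reagents that add atoms: none
Why: buffered Dess–Martin oxidation gives the β,γ-unsaturated aldehyde under neutral conditions that should neither epimerise C5 nor move the isopropenyl double bond into conjugation.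

Step 18
Reactants: 25 (2S,3S,4R)-4-[(2S)-4-(bromomethyl)-5-oxo-2,5-dihydrofuran-2-yl]-3-ethenyl-3-methyl-2-(prop-1-en-2-yl)-4-[(triethylsilyl)oxy]butanal
Product: 27 (3aS,4R,5S,6S,7R,7aS)-6-ethenyl-4-hydroxy-6-methyl-3-methylidene-5-(prop-1-en-2-yl)-7-[(triethylsilyl)oxy]-3a,4,5,6,7,7a-hexahydro-1-benzofuran-2(3H)-one, via allylchromium 26 (not isolated)
Conditions: CrCl2 (5 equiv), THF, 0.005 M, rt
Reagents that add atoms: none
Why: Two equivalents of CrCl2 reduce the allylic C13–Br bond to the trivalent-chromium allyl species 26, which adds through its γ-carbon C7 to the tethered C6 aldehyde in a closed six-membered Zimmerman–Traxler transition state (Nozaki–Hiyama allylation) and so delivers the exo-methylene lactone and the C6 alkoxide directly. The closest known reaction types are the CrCl2-mediated additions of 3-(bromomethyl)furan-2(5H)-ones to aldehydes, which give anti-configured β-(hydroxyalkyl)-α-methylene-γ-butyrolactones, and intramolecular Nozaki–Hiyama cyclisations of 2-(bromomethyl)acrylates onto aldehydes. Ring A (cyclohexane C5–C10) closes in a 6-exo-trig mode with respect to the aldehyde carbonyl, the nucleophilic carbon C7 being a ring atom of the butenolide. C7 is controlled by C8, because the four-atom tether C8–C9–C10–C5 can only reach the butenolide face that carries C9, so the lactone becomes cis-fused (H7 and H8 cis). C6 is controlled by the chair–chair (trans-decalin-like) transition state in which the aldehyde substituent, the C5 isopropenyl, the C9 silyloxy and the C10 vinyl groups are equatorial and C8 is held E to the CH2Cr group by the ring, which places the C6 oxygen anti to C8, that is equatorial and trans to C11. The step needs γ- over α-attack (six- versus eight-membered ring), one aldehyde face (the all-equatorial transition state) and survival of the epimerisable aldehyde (neutral, non-basic chromium conditions under which lactone, silyl ether and alkenes are inert).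

Step 19
Reactants: 27 (3aS,4R,5S,6S,7R,7aS)-6-ethenyl-4-hydroxy-6-methyl-3-methylidene-5-(prop-1-en-2-yl)-7-[(triethylsilyl)oxy]-3a,4,5,6,7,7a-hexahydro-1-benzofuran-2(3H)-one
Product: 28 (3aS,4R,5S,6S,7R,7aS)-6-ethenyl-6-methyl-3-methylidene-2-oxo-5-(prop-1-en-2-yl)-7-[(triethylsilyl)oxy]octahydro-1-benzofuran-4-yl 2-methylpropanoate
Conditions: 2-methylpropanoyl chloride, pyridine, DMAP (cat.), CH2Cl2, 0 °C → rt
Reagents that add atoms: 2-methylpropanoyl chloride, CC(C)C(Cl)=O
Why: acylation of the only free hydroxyl (C6–OH) installs the isobutyrate with retention at C6, the C9 oxygen being masked as its silyl ether.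

Step 20
Reactants: 28 (3aS,4R,5S,6S,7R,7aS)-6-ethenyl-6-methyl-3-methylidene-2-oxo-5-(prop-1-en-2-yl)-7-[(triethylsilyl)oxy]octahydro-1-benzofuran-4-yl 2-methylpropanoate
Product: 29 (3aS,4R,5S,6S,7R,7aS)-6-ethenyl-7-hydroxy-6-methyl-3-methylidene-2-oxo-5-(prop-1-en-2-yl)octahydro-1-benzofuran-4-yl 2-methylpropanoate
Conditions: HF·pyridine, pyridine, THF, 0 °C → rt
Reagents that add atoms: none
Why: buffered fluoride cleaves the triethylsilyl ether without base, so the ester cannot migrate and the methylene lactone is not attacked.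

Step 21
Reactants: 29 (3aS,4R,5S,6S,7R,7aS)-6-ethenyl-7-hydroxy-6-methyl-3-methylidene-2-oxo-5-(prop-1-en-2-yl)octahydro-1-benzofuran-4-yl 2-methylpropanoate
Product: 30 (3aS,4R,5S,6S,7R,7aS)-6-ethenyl-7-hydroxy-5-(3-hydroxyprop-1-en-2-yl)-6-methyl-3-methylidene-2-oxooctahydro-1-benzofuran-4-yl 2-methylpropanoate
Conditions: SeO2 (0.3 equiv), t-BuOOH, CH2Cl2, rt
Reagents that add atoms: tert-butyl hydroperoxide, CC(C)(C)OO (terminal oxidant; the oxygen is passed on by the SeO2 catalyst, O=[Se]=O)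
Why: the selenium dioxide ene/[2,3] allylic oxidation should take place at the methyl group of the electron-rich isopropenyl unit, since the vinyl group has no allylic hydrogen, the methylene lactone is electron-poor and C5–H is flanked by a quaternary carbon.

Step 22
Reactants: 30 (3aS,4R,5S,6S,7R,7aS)-6-ethenyl-7-hydroxy-5-(3-hydroxyprop-1-en-2-yl)-6-methyl-3-methylidene-2-oxooctahydro-1-benzofuran-4-yl 2-methylpropanoate
Product: 31 (3aS,4S,5S,6S,7R,7aS)-6-ethenyl-7-hydroxy-5-[(2S)-2-(hydroxymethyl)oxiran-2-yl]-6-methyl-3-methylidene-2-oxooctahydro-1-benzofuran-4-yl 2-methylpropanoate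
Conditions: Ti(Oi-Pr)4 (20 mol%), L-(+)-diethyl tartrate (24 mol%), t-BuOOH, 4 Å molecular sieves, CH2Cl2, −20 °C
Reagents that add atoms: tert-butyl hydroperoxide, CC(C)(C)OO
Why: Sharpless asymmetric epoxidation acts only on the allylic alcohol alkene, and the L-(+)-tartrate catalyst should deliver oxygen to the face that gives the (S)-2-substituted glycidol (as with 2-methylprop-2-en-1-ol), which is the C4 configuration of the target.

Step 23
Reactants: 31 (3aS,4S,5S,6S,7R,7aS)-6-ethenyl-7-hydroxy-5-[(2S)-2-(hydroxymethyl)oxiran-2-yl]-6-methyl-3-methylidene-2-oxooctahydro-1-benzofuran-4-yl 2-methylpropanoate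
Product: 32 (3aS,4S,5S,6S,7R,7aS)-6-ethenyl-5-[(2R)-2-formyloxiran-2-yl]-7-hydroxy-6-methyl-3-methylidene-2-oxooctahydro-1-benzofuran-4-yl 2-methylpropanoate
Conditions: TEMPO (10 mol%), PhI(OAc)2, CH2Cl2, rt
Reagents that add atoms: none
Why: the oxoammonium oxidation is selective for the primary alcohol over the hindered secondary C9–OH and stops at the aldehyde (the C4 descriptor changes from S to R only through the CIP priorities).

## Compound list

1 | (S)-2,2-dimethyl-1,3-dioxolane-4-carbaldehyde ((S)-glyceraldehyde acetonide) | O=C[C@@H]1COC(C)(C)O1 | starting material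
2 | (R)-4-ethynyl-2,2-dimethyl-1,3-dioxolane | C#C[C@@H]1COC(C)(C)O1 | intermediate
3 | lithium acetylide of 2 | [Li]C#C[C@@H]1COC(C)(C)O1 | intermediate
4 | methyl 3-[(4R)-2,2-dimethyl-1,3-dioxolan-4-yl]prop-2-ynoate | COC(=O)C#C[C@@H]1COC(C)(C)O1 | intermediate
5 | methyl (2Z)-3-[(4R)-2,2-dimethyl-1,3-dioxolan-4-yl]but-2-enoate | COC(=O)/C=C(C)\[C@@H]1COC(C)(C)O1 | intermediate
6 | (2Z)-3-[(4R)-2,2-dimethyl-1,3-dioxolan-4-yl]but-2-en-1-ol | OC/C=C(C)\[C@@H]1COC(C)(C)O1 | intermediate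
7 | 3-methylbut-2-enoic acid | CC(C)=CC(O)=O | starting material
8 | (2Z)-3-[(4R)-2,2-dimethyl-1,3-dioxolan-4-yl]but-2-en-1-yl 3-methylbut-2-enoate | CC(C)=CC(=O)OC/C=C(C)\[C@@H]1COC(C)(C)O1 | intermediate
9 | lithium dienolate of 8 (O–Li cis to the isopropenyl group) | [Li+].C=C(C)/C=C(\[O-])OC/C=C(C)\[C@@H]1COC(C)(C)O1 | intermediate
10 | trimethylsilyl ketene acetal of 8 (Me3SiO cis to the isopropenyl group) | C=C(C)/C=C(\O[Si](C)(C)C)OC/C=C(C)\[C@@H]1COC(C)(C)O1 | intermediate
11 | trimethylsilyl ester of 12 | C[Si](C)(C)OC(=O)[C@@H](C(C)=C)[C@](C)(C=C)[C@@H]1COC(C)(C)O1 | intermediate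
12 | (2S,3S)-3-[(4R)-2,2-dimethyl-1,3-dioxolan-4-yl]-3-methyl-2-(prop-1-en-2-yl)pent-4-enoic acid | OC(=O)[C@@H](C(C)=C)[C@](C)(C=C)[C@@H]1COC(C)(C)O1 | intermediate
13 | (2S,3S)-3-[(4R)-2,2-dimethyl-1,3-dioxolan-4-yl]-3-methyl-2-(prop-1-en-2-yl)pent-4-en-1-ol | OC[C@@H](C(C)=C)[C@](C)(C=C)[C@@H]1COC(C)(C)O1 | intermediate
14 | 4-methoxybenzyl ether of 13 | COc1ccc(COC[C@@H](C(C)=C)[C@](C)(C=C)[C@@H]2COC(C)(C)O2)cc1 | intermediate
15 | (2R,3S,4S)-3-ethenyl-5-[(4-methoxyphenyl)methoxy]-3-methyl-4-(prop-1-en-2-yl)pentane-1,2-diol | COc1ccc(COC[C@@H](C(C)=C)[C@](C)(C=C)[C@@H](O)CO)cc1 | intermediate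
16 | 1,2-bis(triethylsilyl) ether of 15 | COc1ccc(COC[C@@H](C(C)=C)[C@](C)(C=C)[C@@H](O[Si](CC)(CC)CC)CO[Si](CC)(CC)CC)cc1 | intermediate
17 | (2R,3S,4S)-3-ethenyl-5-[(4-methoxyphenyl)methoxy]-3-methyl-4-(prop-1-en-2-yl)-2-[(triethylsilyl)oxy]pentanal | COc1ccc(COC[C@@H](C(C)=C)[C@](C)(C=C)[C@@H](O[Si](CC)(CC)CC)C=O)cc1 | intermediate
18 | 1-methoxy-4-[(prop-2-yn-1-yloxy)methyl]benzene | C#CCOCc1ccc(OC)cc1 | starting material
19 | (4S,5R,6S,7S)-6-ethenyl-1,8-bis[(4-methoxyphenyl)methoxy]-6-methyl-7-(prop-1-en-2-yl)-5-[(triethylsilyl)oxy]oct-2-yn-4-ol | COc1ccc(COC[C@@H](C(C)=C)[C@](C)(C=C)[C@@H](O[Si](CC)(CC)CC)[C@@H](O)C#CCOCc2ccc(OC)cc2)cc1 | intermediate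
20 | sodium alkenylalanate from 19 (five-membered O–Al–C=C chelate, aluminium on the distal alkyne carbon) | [Na+].COc1ccc(COC[C@@H](C(C)=C)[C@](C)(C=C)[C@@H](O[Si](CC)(CC)CC)[C@H]3O[Al-](OCCOC)(OCCOC)C(COCc2ccc(OC)cc2)=C3)cc1 | intermediate
21 | (2Z,4S,5R,6S,7S)-6-ethenyl-2-iodo-1,8-bis[(4-methoxyphenyl)methoxy]-6-methyl-7-(prop-1-en-2-yl)-5-[(triethylsilyl)oxy]oct-2-en-4-ol | COc1ccc(COC[C@@H](C(C)=C)[C@](C)(C=C)[C@@H](O[Si](CC)(CC)CC)[C@@H](O)/C=C(\I)COCc2ccc(OC)cc2)cc1 | intermediate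
22 | (5S)-5-{(1R,2S,3S)-2-ethenyl-4-[(4-methoxyphenyl)methoxy]-2-methyl-3-(prop-1-en-2-yl)-1-[(triethylsilyl)oxy]butyl}-3-{[(4-methoxyphenyl)methoxy]methyl}furan-2(5H)-one | COc1ccc(COC[C@@H](C(C)=C)[C@](C)(C=C)[C@@H](O[Si](CC)(CC)CC)[C@H]3OC(=O)C(COCc2ccc(OC)cc2)=C3)cc1 | intermediate
23 | (5S)-5-{(1R,2S,3S)-2-ethenyl-4-hydroxy-2-methyl-3-(prop-1-en-2-yl)-1-[(triethylsilyl)oxy]butyl}-3-(hydroxymethyl)furan-2(5H)-one | OC[C@@H](C(C)=C)[C@](C)(C=C)[C@@H](O[Si](CC)(CC)CC)[C@H]1OC(=O)C(CO)=C1 | intermediate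
24 | (5S)-3-(bromomethyl)-5-{(1R,2S,3S)-2-ethenyl-4-hydroxy-2-methyl-3-(prop-1-en-2-yl)-1-[(triethylsilyl)oxy]butyl}furan-2(5H)-one | OC[C@@H](C(C)=C)[C@](C)(C=C)[C@@H](O[Si](CC)(CC)CC)[C@H]1OC(=O)C(CBr)=C1 | intermediate
25 | (2S,3S,4R)-4-[(2S)-4-(bromomethyl)-5-oxo-2,5-dihydrofuran-2-yl]-3-ethenyl-3-methyl-2-(prop-1-en-2-yl)-4-[(triethylsilyl)oxy]butanal | O=C[C@@H](C(C)=C)[C@](C)(C=C)[C@@H](O[Si](CC)(CC)CC)[C@H]1OC(=O)C(CBr)=C1 | intermediate
26 | allylchromium dichloride derived from 25 | O=C[C@@H](C(C)=C)[C@](C)(C=C)[C@@H](O[Si](CC)(CC)CC)[C@H]1OC(=O)C(C[Cr](Cl)Cl)=C1 | intermediate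
27 | (3aS,4R,5S,6S,7R,7aS)-6-ethenyl-4-hydroxy-6-methyl-3-methylidene-5-(prop-1-en-2-yl)-7-[(triethylsilyl)oxy]-3a,4,5,6,7,7a-hexahydro-1-benzofuran-2(3H)-one | C=C[C@@]1(C)[C@H](C(C)=C)[C@@H](O)[C@@H]2C(=C)C(=O)O[C@@H]2[C@@H]1O[Si](CC)(CC)CC | intermediate
28 | (3aS,4R,5S,6S,7R,7aS)-6-ethenyl-6-methyl-3-methylidene-2-oxo-5-(prop-1-en-2-yl)-7-[(triethylsilyl)oxy]octahydro-1-benzofuran-4-yl 2-methylpropanoate | C=C[C@@]1(C)[C@H](C(C)=C)[C@@H](OC(=O)C(C)C)[C@@H]2C(=C)C(=O)O[C@@H]2[C@@H]1O[Si](CC)(CC)CC | intermediate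
29 | (3aS,4R,5S,6S,7R,7aS)-6-ethenyl-7-hydroxy-6-methyl-3-methylidene-2-oxo-5-(prop-1-en-2-yl)octahydro-1-benzofuran-4-yl 2-methylpropanoate | C=C[C@@]1(C)[C@H](C(C)=C)[C@@H](OC(=O)C(C)C)[C@@H]2C(=C)C(=O)O[C@@H]2[C@@H]1O | intermediate
30 | (3aS,4R,5S,6S,7R,7aS)-6-ethenyl-7-hydroxy-5-(3-hydroxyprop-1-en-2-yl)-6-methyl-3-methylidene-2-oxooctahydro-1-benzofuran-4-yl 2-methylpropanoate | C=C[C@@]1(C)[C@H](C(=C)CO)[C@@H](OC(=O)C(C)C)[C@@H]2C(=C)C(=O)O[C@@H]2[C@@H]1O | intermediate
31 | (3aS,4S,5S,6S,7R,7aS)-6-ethenyl-7-hydroxy-5-[(2S)-2-(hydroxymethyl)oxiran-2-yl]-6-methyl-3-methylidene-2-oxooctahydro-1-benzofuran-4-yl 2-methylpropanoate | C=C[C@@]1(C)[C@H]([C@]2(CO)CO2)[C@@H](OC(=O)C(C)C)[C@@H]2C(=C)C(=O)O[C@@H]2[C@@H]1O | intermediate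
32 | (3aS,4S,5S,6S,7R,7aS)-6-ethenyl-5-[(2R)-2-formyloxiran-2-yl]-7-hydroxy-6-methyl-3-methylidene-2-oxooctahydro-1-benzofuran-4-yl 2-methylpropanoate (CNP0127398.1) | C=C[C@@]1(C)[C@H]([C@]2(C=O)CO2)[C@@H](OC(=O)C(C)C)[C@@H]2C(=C)C(=O)O[C@@H]2[C@@H]1O | target

## Step count and risks

Total step count: 23. Longest linear sequence: 23 steps (1 → 32); 7 and 18 enter as commercial partners.

Three steps most likely to fail:

1. Step 6 (Ireland–Claisen). What may go wrong: the dioxolane stereocentre may differentiate the two faces of C10 too weakly or in the opposite sense, or the dienolate geometry may erode, so that the C5/C10 pair forms with poor facial or relative selectivity. Fallback, setting out from 6 and returning at 12: 1,2-induction is replaced by 1,3-chirality transfer from a carbinol. Oxidation of 6 (MnO2, CH2Cl2) gives (2Z)-3-[(4R)-2,2-dimethyl-1,3-dioxolan-4-yl]but-2-enal F1. Copper-catalysed enantioselective 1,2-silylation (CuCl, NaOt-Bu, chiral bisphosphine, Me2PhSi–B(pin), MeOH) should give (1S,2Z)-1-[dimethyl(phenyl)silyl]-3-[(4R)-2,2-dimethyl-1,3-dioxolan-4-yl]but-2-en-1-ol F2. Esterification with 7 (N,N'-dicyclohexylcarbodiimide, DMAP) gives its 3-methylbut-2-enoate F3. Ireland–Claisen rearrangement of this ester (LiN(i-Pr)2, Me3SiCl) passes through a chair with the silyl group equatorial, so the carbinol configuration and not the dioxolane selects the face of C10; it should give the (E)-5-[dimethyl(phenyl)silyl] analogue of acid 12 F4. Protodesilylation (Bu4NF, DMSO, 80 °C) returns 12.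

2. Step 18 (key cyclisation). What may go wrong: the β,γ-unsaturated aldehyde may epimerise at C5 or isomerise into conjugation before it is captured, or the allylchromium may be protonated or couple intermolecularly faster than it cyclises. Fallback, setting out from 17 and returning at 27: the C6–C7 bond is made by a ketyl radical on a butenolide that carries no bromomethyl group, and C13 is added afterwards. Nozaki–Hiyama–Kishi coupling of 17 with ethyl (Z)-3-iodoacrylate (CrCl2, NiCl2 cat., DMF) and spontaneous lactonisation gives the C13-free butenolide 4-methoxybenzyl ether F5. DDQ gives the primary alcohol F6, and Dess–Martin periodinane gives the aldehyde F7. SmI2 (THF–MeOH, −78 °C) generates the C6 ketyl, which should add 6-exo to C7 on the butenolide face cis to the tether with the samarium-bound oxygen equatorial; protonation of the samarium enolate gives the saturated cis-fused hydroxy lactone F8. Aminomethylation of its dianion (LiN(i-Pr)2, then Me2N=CH2 iodide) gives the α-(dimethylaminomethyl) lactone F9, and N-methylation (MeI) with elimination (NaHCO3) returns 27.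

3. Step 21 (allylic oxidation). What may go wrong: over-oxidation of the new allylic alcohol to the enal, and competing oxidation at the tertiary allylic C5–H, may erode the yield on a late intermediate. Fallback, setting out from 29 and returning at 30: the oxygen is introduced by halogenation and substitution. Ene-type chlorination of the isopropenyl group (Ca(OCl)2, solid CO2, CH2Cl2–H2O, 0 °C) gives the 3-chloroprop-1-en-2-yl compound F10. Displacement with HCO2Na (Bu4NI cat., DMF, 40 °C) gives the allylic formate F11, and KHCO3 in MeOH–H2O at 0 °C cleaves the formate without touching the isobutyrate and returns 30.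

Further compounds

F1 | step 6 | (2Z)-3-[(4R)-2,2-dimethyl-1,3-dioxolan-4-yl]but-2-enal | O=C/C=C(C)\[C@@H]1COC(C)(C)O1
F2 | step 6 | (1S,2Z)-1-[dimethyl(phenyl)silyl]-3-[(4R)-2,2-dimethyl-1,3-dioxolan-4-yl]but-2-en-1-ol | O[C@@H]([Si](C)(C)c1ccccc1)/C=C(C)\[C@@H]1COC(C)(C)O1
F3 | step 6 | 3-methylbut-2-enoate of F2 | CC(C)=CC(=O)O[C@@H]([Si](C)(C)c1ccccc1)/C=C(C)\[C@@H]1COC(C)(C)O1
F4 | step 6 | (E)-5-[dimethyl(phenyl)silyl] analogue of acid 12 (C2, C3 and dioxolane configured as in 12) | OC(=O)[C@@H](C(C)=C)[C@](C)(/C=C/[Si](C)(C)c1ccccc1)[C@@H]1COC(C)(C)O1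
F5 | step 18 | (5S)-5-{(1R,2S,3S)-2-ethenyl-4-[(4-methoxyphenyl)methoxy]-2-methyl-3-(prop-1-en-2-yl)-1-[(triethylsilyl)oxy]butyl}furan-2(5H)-one | COc1ccc(COC[C@@H](C(C)=C)[C@](C)(C=C)[C@@H](O[Si](CC)(CC)CC)[C@H]2OC(=O)C=C2)cc1
F6 | step 18 | (5S)-5-{(1R,2S,3S)-2-ethenyl-4-hydroxy-2-methyl-3-(prop-1-en-2-yl)-1-[(triethylsilyl)oxy]butyl}furan-2(5H)-one | OC[C@@H](C(C)=C)[C@](C)(C=C)[C@@H](O[Si](CC)(CC)CC)[C@H]1OC(=O)C=C1
F7 | step 18 | (2S,3S,4R)-3-ethenyl-3-methyl-4-[(2S)-5-oxo-2,5-dihydrofuran-2-yl]-2-(prop-1-en-2-yl)-4-[(triethylsilyl)oxy]butanal | O=C[C@@H](C(C)=C)[C@](C)(C=C)[C@@H](O[Si](CC)(CC)CC)[C@H]1OC(=O)C=C1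
F8 | step 18 | 3-unsubstituted (saturated) analogue of 27 (ring stereocentres as in 27) | C=C[C@@]1(C)[C@H](C(C)=C)[C@@H](O)[C@@H]2CC(=O)O[C@@H]2[C@@H]1O[Si](CC)(CC)CC
F9 | step 18 | 3-[(dimethylamino)methyl] derivative of F8 (C3 unassigned) | C=C[C@@]1(C)[C@H](C(C)=C)[C@@H](O)[C@@H]2C(CN(C)C)C(=O)O[C@@H]2[C@@H]1O[Si](CC)(CC)CC
F10 | step 21 | 5-(3-chloroprop-1-en-2-yl) analogue of 29 | C=C[C@@]1(C)[C@H](C(=C)CCl)[C@@H](OC(=O)C(C)C)[C@@H]2C(=C)C(=O)O[C@@H]2[C@@H]1O
F11 | step 21 | formate ester of 30 at the primary allylic hydroxyl | C=C[C@@]1(C)[C@H](C(=C)COC=O)[C@@H](OC(=O)C(C)C)[C@@H]2C(=C)C(=O)O[C@@H]2[C@@H]1O
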